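At 59 °C, the best reading of the dusk run was 20.0% of the target that run could hold, far more than the 0.600% read in the autumn run at 100 °C. That comparison is your way into the four new flasks.

all flasks: starting material 0.10 M

| run | coupling partner | temperature | remark | time |
|---|---|---|---|---|
| dusk | 0.030 M | 59 °C | run made earlier |  |
| autumn | 0.12 M | 100 °C | run made earlier |  |
| Friday's | 0.0600 M | 115 °C |  | 30 h |
| Saturday's | 0.0600 M | 65 °C |  | 30 h |
| Sunday's | 0.0600 M | 40 °C |  | 30 h |
| Wednesday's | 0.0600 M | 90 °C |  | 30 h |

| dusk: time / h | dusk: target / % | autumn: time / h | autumn: target / % |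
|---|---|---|---|
| 60.0 | 6.0 | 3.00 | 0.4 |
| 120 | 2.7 | 5.00 | 0.6 |
| 144 | 3.0 | 10.0 | 0 |
| 240 | 0.6 | 20.0 | 0.3 |
| 288 | 0.2 | 40.0 | 0 |

(standard deviation of a reading: 0.5 percentage points)

- the earlier runs were read with a standard deviation of 0.5 percentage points

- the flask that comes out highest in amount of target, in percent of the starting material charged, or "all alike" when all lie within 1.5 percentage points (Friday's / Saturday's / Sunday's / Wednesday's / all alike)
- target at the end, in percent of the starting material charged, Friday's
- target at the end, in percent of the starting material charged, Saturday's
- target at the end, in percent of the starting material charged, Sunday's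
- target at the end, in percent of the starting material charged, Wednesday's

Start with the ceiling, 60.0% for each new flask: the smaller charge as a fraction of the starting material charged, taking one of each per target. Here the coupling partner is the limiting reagent. The four flasks share their charges and time and differ in temperature, and Sunday's is the coldest, so I bracket that one.

From above, target in Sunday's stands at most at 60.0%. From below, I put the dusk share on that ceiling and get 12.0%. This floor is my judgement, not a proof. The dusk readings fall from 6.0% to 0.2%, so target goes again in that run, and the autumn run, at 100 °C and 0.12 M of coupling partner, gives the lower share. I expect the cold to slow both loss and making, and Sunday's has less time, 30 h against the 60.0 h of that best dusk reading. My hand stops at this bracket.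

The forecast names Sunday's, with 4.8% there, 4.5% for Saturday's, 0.05% for Wednesday's and 0% for Friday's: “Sunday's and Saturday's are close, with Sunday's slightly ahead.” Its Sunday's value lies below my floor, so the two reckonings differ.

    starting material + coupling partner → second isomer (k = 0.00264 L mol⁻¹ s⁻¹, Ea = 92.0 kJ mol⁻¹)
    starting material + coupling partner → isomer of the product (k = 5.37 × 10⁻⁵ L mol⁻¹ s⁻¹, Ea = 88.0 kJ mol⁻¹)
    2 coupling partner → homo dimer (k = 0.0137 L mol⁻¹ s⁻¹, Ea = 89.0 kJ mol⁻¹)
    starting material + coupling partner ⇌ target (K = 3.50 L mol⁻¹, k = 0.00205 L mol⁻¹ s⁻¹, Ea = 60.0 kJ mol⁻¹, ΔH = −70.0 kJ mol⁻¹)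
    (constants at 90 °C)

Sunday's comes out highest, at 20.2%, inside the bracket; Saturday's gives 5.43%, Wednesday's 0% and Friday's 0%. In Sunday's, homo dimer holds 37.9% of the coupling partner charged at 30.0 h. The target in Sunday's reaches 33.7% of its ceiling. Now give Sunday's flask 0.24 M of coupling partner: starting material becomes limiting, the ceiling rises to 100%, and the same share gives 33.7%. The computed result is 40.0%.

All runs are simulated with constants of no real substance; scatter was added.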